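**Retrosynthetic overview**
1. Target ⇐ triol (acetylation) ⇐ acid opening of a Sharpless 2,3-epoxy alcohol ⇐ (E)-allylic alcohol ⇐ C13 methyl ketone (olefination, reduction).
2. C4 quaternary centre ⇐ late ester-enolate methylation; C8 methyl ⇐ ketone methylenation and hydrogenation; C9 quaternary centre and the C1=C10 alkene ⇐ deconjugative methylation of a bicyclic enone.
3. Ring B ⇐ aldol condensation of a 1,5-diketone ⇐ key intermolecular Michael addition of a regiodefined ring A cyclohexanone enolate to an α-silyl vinyl ketone carrying C6–C9 and C11–C13.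
4. Ring A fragment ⇐ Rh/BINAP asymmetric 1,4-addition of an aryl group (masked C18 carboxyl) to cyclohexenone with enolate trapping; acceptor ⇐ ethyl 5-oxohexanoate.
5. Ring order: ring A (from cyclohexenone) first, then ring B by Michael/aldol annulation.

Assumption: atom labels in the explanations follow halimane numbering (ring A C1–C5/C10, ring B C5–C10, side chain C11–C16, ester carbon C18).

**Step 1**
Reactants: 1 ethyl 5-oxohexanoate
Product: 2 ethyl 4-(2-methyl-1,3-dioxolan-2-yl)butanoate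
Conditions: HOCH2CH2OH, TsOH (cat.), toluene, reflux, Dean–Stark
Reagents that add atoms: ethane-1,2-diol OCCO
Why: Acid-catalysed ketalisation with azeotropic water removal masks the methyl ketone (future C13) and leaves the ester free.

**Step 2**
Reactants: 2 ethyl 4-(2-methyl-1,3-dioxolan-2-yl)butanoate
Product: 3 N-methoxy-N-methyl-4-(2-methyl-1,3-dioxolan-2-yl)butanamide
Conditions: MeNH(OMe)·HCl, i-PrMgCl, THF, −20 to 0 °C
Reagents that add atoms: N,O-dimethylhydroxylamine hydrochloride CNOC.Cl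
Why: Weinreb amide formation by aminolysis of the ester with the chloromagnesium amide, which sets up a clean single acylation in the next step.

**Step 3**
Reactants: 3 N-methoxy-N-methyl-4-(2-methyl-1,3-dioxolan-2-yl)butanamide; 4 (1-bromoethenyl)trimethylsilane
Product: 6 6-(2-methyl-1,3-dioxolan-2-yl)-2-(trimethylsilyl)hex-1-en-3-one, via Grignard reagent 5 (not isolated)
Conditions: 4, Mg, THF, 50 °C; then 3, THF, −20 to 0 °C; cold aq NH4Cl
Reagents that add atoms: none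
Why: Grignard acylation of a Weinreb amide stops at the ketone through the chelated tetrahedral intermediate and gives the α-silyl vinyl ketone used as Michael acceptor.

**Step 4**
Reactants: 7 1-bromo-4-methoxybenzene
Product: 9 (4-methoxyphenyl)tri(propan-2-yloxy)titanium, via aryllithium 8 (not isolated)
Conditions: n-BuLi, THF, −78 °C; ClTi(OiPr)3, −78 °C to rt
Reagents that add atoms: chlorotri(propan-2-yloxy)titanium CC(C)O[Ti](Cl)(OC(C)C)OC(C)C
Why: Bromine–lithium exchange followed by transmetalation gives the aryl titanate needed for an aprotic conjugate addition; its ipso carbon becomes C18.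

**Step 5**
Reactants: 10 cyclohex-2-en-1-one; 9 (4-methoxyphenyl)tri(propan-2-yloxy)titanium
Product: 12 trimethyl{[(3R)-3-(4-methoxyphenyl)cyclohex-1-en-1-yl]oxy}silane, via titanium enolate 11 (not isolated)
Conditions: [Rh(OH)((R)-BINAP)]2 (1.5 mol %), THF, 20 °C; then LiOiPr, Me3SiCl
Reagents that add atoms: chlorotrimethylsilane C[Si](C)(C)Cl
Why: Rhodium/BINAP-catalysed asymmetric 1,4-addition (Hayashi–Miyaura type) delivers the aryl group to one enone face to give the 3R centre (future C4), and silylation of the titanium enolate keeps the C10–C5 enolate regiochemistry.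

**Step 6**
Reactants: 12 trimethyl{[(3R)-3-(4-methoxyphenyl)cyclohex-1-en-1-yl]oxy}silane; 6 6-(2-methyl-1,3-dioxolan-2-yl)-2-(trimethylsilyl)hex-1-en-3-one
Product: 15 (2S,3R)-3-(4-methoxyphenyl)-2-[6-(2-methyl-1,3-dioxolan-2-yl)-3-oxohexyl]cyclohexan-1-one, via lithium enolate 13 (not isolated), via silyl diketone 14 (not isolated)
Conditions: MeLi, THF, 0 °C; 6, −78 to −20 °C; aq NH4Cl; then KF (cat.), MeOH, rt
Reagents that add atoms: none
Why: Key intermolecular Michael addition (Stork–Ganem variant of the Robinson annulation): the regiodefined enolate adds through C5 to the α-silyl enone, and the new C5 centre forms trans to the C4 aryl group (attack anti to the neighbouring substituent, also the diequatorial thermodynamic product).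

**Step 7**
Reactants: 15 (2S,3R)-3-(4-methoxyphenyl)-2-[6-(2-methyl-1,3-dioxolan-2-yl)-3-oxohexyl]cyclohexan-1-one
Product: 16 (1R,2S)-2-[6-(2-methyl-1,3-dioxolan-2-yl)-3-oxohexyl]-3-oxocyclohexane-1-carboxylic acid
Conditions: RuCl3 (5 mol %), NaIO4, NaHCO3, MeCN/EtOAc/H2O, 0 °C to rt; then acidify to pH 4
Reagents that add atoms: sodium periodate [Na+].[O-]I(=O)(=O)=O; water O
Why: Ruthenium tetroxide oxidation degrades the electron-rich anisyl ring to the carboxylic acid (C18), while the saturated ketones and the buffered ketal are expected to survive and C4/C5 are untouched.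

**Step 8**
Reactants: 16 (1R,2S)-2-[6-(2-methyl-1,3-dioxolan-2-yl)-3-oxohexyl]-3-oxocyclohexane-1-carboxylic acid
Product: 17 methyl (1R,2S)-2-[6-(2-methyl-1,3-dioxolan-2-yl)-3-oxohexyl]-3-oxocyclohexane-1-carboxylate
Conditions: Me3SiCHN2, MeOH/toluene, 0 °C
Reagents that add atoms: (trimethylsilyl)diazomethane C[Si](C)(C)C=[N+]=[N-]
Why: Neutral esterification by a diazoalkane avoids base or acid at the epimerisable centres and the ketal.

**Step 9**
Reactants: 17 methyl (1R,2S)-2-[6-(2-methyl-1,3-dioxolan-2-yl)-3-oxohexyl]-3-oxocyclohexane-1-carboxylate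
Product: 18 methyl (1R,8aS)-5-[2-(2-methyl-1,3-dioxolan-2-yl)ethyl]-6-oxo-1,2,3,4,6,7,8,8a-octahydronaphthalene-1-carboxylate
Conditions: NaOMe (0.3 equiv), MeOH, rt to 50 °C
Reagents that add atoms: none
Why: Intramolecular aldol condensation (second stage of a Robinson annulation) closes ring B as the conjugated enone, and the trans C4/C5 arrangement is also the thermodynamic one.

**Step 10**
Reactants: 18 methyl (1R,8aS)-5-[2-(2-methyl-1,3-dioxolan-2-yl)ethyl]-6-oxo-1,2,3,4,6,7,8,8a-octahydronaphthalene-1-carboxylate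
Product: 20 methyl (1R,5R,8aS)-5-methyl-5-[2-(2-methyl-1,3-dioxolan-2-yl)ethyl]-6-oxo-1,2,3,5,6,7,8,8a-octahydronaphthalene-1-carboxylate, via potassium dienolate 19 (not isolated)
Conditions: t-BuOK (1.1 equiv), t-BuOH/THF, 0 °C; MeI, 0 °C to rt
Reagents that add atoms: iodomethane CI
Why: Deconjugative α-alkylation of the thermodynamic heteroannular dienolate: MeI attacks C9 axially on the face of the axial C5–H, which sets the C9 quaternary centre and moves the alkene to C1=C10.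

**Step 11**
Reactants: 20 methyl (1R,5R,8aS)-5-methyl-5-[2-(2-methyl-1,3-dioxolan-2-yl)ethyl]-6-oxo-1,2,3,5,6,7,8,8a-octahydronaphthalene-1-carboxylate
Product: 21 methyl (1R,5S,8aS)-5-methyl-6-methylidene-5-[2-(2-methyl-1,3-dioxolan-2-yl)ethyl]-1,2,3,5,6,7,8,8a-octahydronaphthalene-1-carboxylate
Conditions: Ph3PCH3Br, t-BuOK, toluene, 90 °C
Reagents that add atoms: methyltriphenylphosphonium bromide C[P+](c1ccccc1)(c1ccccc1)c1ccccc1.[Br-]
Why: Wittig methylenation converts the hindered C8 ketone into the exocyclic alkene that carries the future C8 methyl carbon.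

**Step 12**
Reactants: 21 methyl (1R,5S,8aS)-5-methyl-6-methylidene-5-[2-(2-methyl-1,3-dioxolan-2-yl)ethyl]-1,2,3,5,6,7,8,8a-octahydronaphthalene-1-carboxylate
Product: 22 methyl (1R,5S,6R,8aS)-5,6-dimethyl-5-[2-(2-methyl-1,3-dioxolan-2-yl)ethyl]-1,2,3,5,6,7,8,8a-octahydronaphthalene-1-carboxylate
Conditions: H2 (1 atm), Pd/C (5 %), EtOAc, rt
Reagents that add atoms: none
Why: Catalytic hydrogenation adds hydrogen to the 1,1-disubstituted alkene from the face opposite the axial C9 methyl, giving the equatorial C8 methyl cis to it, while the hindered trisubstituted C1=C10 alkene is not reduced.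

**Step 13**
Reactants: 22 methyl (1R,5S,6R,8aS)-5,6-dimethyl-5-[2-(2-methyl-1,3-dioxolan-2-yl)ethyl]-1,2,3,5,6,7,8,8a-octahydronaphthalene-1-carboxylate
Product: 24 methyl (1S,5S,6R,8aR)-1,5,6-trimethyl-5-[2-(2-methyl-1,3-dioxolan-2-yl)ethyl]-1,2,3,5,6,7,8,8a-octahydronaphthalene-1-carboxylate, via lithium ester enolate 23 (not isolated)
Conditions: LiN(iPr)2, THF, −78 °C; MeI, DMPU, −78 to 0 °C
Reagents that add atoms: iodomethane CI
Why: Ester enolate alkylation at the only acidic C–H (C4): MeI enters from the face opposite the C5–C6 bond (A(1,3)-strain control, as in resin-acid C4 methylations), giving the C4 quaternary centre with the ester on the side of C6.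

**Step 14**
Reactants: 24 methyl (1S,5S,6R,8aR)-1,5,6-trimethyl-5-[2-(2-methyl-1,3-dioxolan-2-yl)ethyl]-1,2,3,5,6,7,8,8a-octahydronaphthalene-1-carboxylate
Product: 25 methyl (1S,5S,6R,8aR)-1,5,6-trimethyl-5-(3-oxobutyl)-1,2,3,5,6,7,8,8a-octahydronaphthalene-1-carboxylate
Conditions: 0.5 M HCl, THF/H2O, rt
Reagents that add atoms: water O
Why: Acid-catalysed acetal hydrolysis unmasks the C13 methyl ketone without affecting the hindered ester or the alkene.

**Step 15**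
Reactants: 25 methyl (1S,5S,6R,8aR)-1,5,6-trimethyl-5-(3-oxobutyl)-1,2,3,5,6,7,8,8a-octahydronaphthalene-1-carboxylate
Product: 26 methyl (1S,5S,6R,8aR)-5-[(3E)-5-ethoxy-3-methyl-5-oxopent-3-en-1-yl]-1,5,6-trimethyl-1,2,3,5,6,7,8,8a-octahydronaphthalene-1-carboxylate
Conditions: (EtO)2P(O)CH2CO2Et, NaH, THF, 0 to 60 °C; chromatography
Reagents that add atoms: triethyl phosphonoacetate CCOC(=O)CP(=O)(OCC)OCC
Why: Horner–Wadsworth–Emmons olefination gives mainly the (E)-trisubstituted enoate (about 5:1 expected), and the minor Z isomer is removed by chromatography.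

**Step 16**
Reactants: 26 methyl (1S,5S,6R,8aR)-5-[(3E)-5-ethoxy-3-methyl-5-oxopent-3-en-1-yl]-1,5,6-trimethyl-1,2,3,5,6,7,8,8a-octahydronaphthalene-1-carboxylate
Product: 27 methyl (1S,5S,6R,8aR)-5-[(3E)-5-hydroxy-3-methylpent-3-en-1-yl]-1,5,6-trimethyl-1,2,3,5,6,7,8,8a-octahydronaphthalene-1-carboxylate
Conditions: i-Bu2AlH (2.2 equiv), CH2Cl2, −78 °C
Reagents that add atoms: none
Why: Hydride reduction of the unhindered conjugated ethyl ester gives the allylic alcohol, while the neopentyl C4 methyl ester is too hindered to react at −78 °C.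

**Step 17**
Reactants: 27 methyl (1S,5S,6R,8aR)-5-[(3E)-5-hydroxy-3-methylpent-3-en-1-yl]-1,5,6-trimethyl-1,2,3,5,6,7,8,8a-octahydronaphthalene-1-carboxylate
Product: 28 methyl (1S,5S,6R,8aR)-5-{2-[(2S,3S)-3-(hydroxymethyl)-2-methyloxiran-2-yl]ethyl}-1,5,6-trimethyl-1,2,3,5,6,7,8,8a-octahydronaphthalene-1-carboxylate
Conditions: Ti(OiPr)4 (10 mol %), L-(+)-diethyl tartrate, t-BuOOH, 4 Å MS, CH2Cl2, −20 °C
Reagents that add atoms: tert-butyl hydroperoxide CC(C)(C)OO
Why: Sharpless asymmetric epoxidation touches only the allylic alcohol, and the L-(+)-tartrate catalyst gives, as with geraniol, the (2S,3S)-epoxy alcohol (13S,14S).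

**Step 18**
Reactants: 28 methyl (1S,5S,6R,8aR)-5-{2-[(2S,3S)-3-(hydroxymethyl)-2-methyloxiran-2-yl]ethyl}-1,5,6-trimethyl-1,2,3,5,6,7,8,8a-octahydronaphthalene-1-carboxylate
Product: 29 methyl (1S,5S,6R,8aR)-1,5,6-trimethyl-5-[(3R,4S)-3,4,5-trihydroxy-3-methylpentyl]-1,2,3,5,6,7,8,8a-octahydronaphthalene-1-carboxylate
Conditions: HClO4 (cat.), THF/H2O, 0 °C
Reagents that add atoms: water O
Why: Acid-catalysed epoxide hydrolysis: water opens the protonated epoxide at the tertiary C13 with inversion while C14 keeps its configuration, which gives the 13R,14S triol.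

**Step 19**
Reactants: 29 methyl (1S,5S,6R,8aR)-1,5,6-trimethyl-5-[(3R,4S)-3,4,5-trihydroxy-3-methylpentyl]-1,2,3,5,6,7,8,8a-octahydronaphthalene-1-carboxylate
Product: 30 methyl (1S,5S,6R,8aR)-5-[(3R,4S)-4,5-bis(acetyloxy)-3-hydroxy-3-methylpentyl]-1,5,6-trimethyl-1,2,3,5,6,7,8,8a-octahydronaphthalene-1-carboxylate
Conditions: Ac2O, pyridine, DMAP (cat.), CH2Cl2, 0 °C
Reagents that add atoms: acetic anhydride CC(=O)OC(C)=O
Why: Acyl transfer acetylates the primary and secondary hydroxyls, while the tertiary C13 hydroxyl is too hindered to react under these conditions.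

**Compound list**
1 | ethyl 5-oxohexanoate | CCOC(=O)CCCC(C)=O | starting material
2 | ethyl 4-(2-methyl-1,3-dioxolan-2-yl)butanoate | CCOC(=O)CCCC1(C)OCCO1 | intermediate
3 | N-methoxy-N-methyl-4-(2-methyl-1,3-dioxolan-2-yl)butanamide | CON(C)C(=O)CCCC1(C)OCCO1 | intermediate
4 | (1-bromoethenyl)trimethylsilane | C=C(Br)[Si](C)(C)C | starting material
5 | [1-(trimethylsilyl)ethenyl]magnesium bromide | C=C([Mg]Br)[Si](C)(C)C | intermediate
6 | 6-(2-methyl-1,3-dioxolan-2-yl)-2-(trimethylsilyl)hex-1-en-3-one | C=C([Si](C)(C)C)C(=O)CCCC1(C)OCCO1 | intermediate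
7 | 1-bromo-4-methoxybenzene | COc1ccc(Br)cc1 | starting material
8 | (4-methoxyphenyl)lithium | [Li]c1ccc(OC)cc1 | intermediate
9 | (4-methoxyphenyl)tri(propan-2-yloxy)titanium | COc1ccc(cc1)[Ti](OC(C)C)(OC(C)C)OC(C)C | intermediate
10 | cyclohex-2-en-1-one | O=C1C=CCCC1 | starting material
11 | {[(3R)-3-(4-methoxyphenyl)cyclohex-1-en-1-yl]oxy}tri(propan-2-yloxy)titanium | CC(C)O[Ti](OC(C)C)(OC(C)C)OC1=C[C@H](c2ccc(OC)cc2)CCC1 | intermediate
12 | trimethyl{[(3R)-3-(4-methoxyphenyl)cyclohex-1-en-1-yl]oxy}silane | C[Si](C)(C)OC1=C[C@H](c2ccc(OC)cc2)CCC1 | intermediate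
13 | lithium (3R)-3-(4-methoxyphenyl)cyclohex-1-en-1-olate | [Li]OC1=C[C@H](c2ccc(OC)cc2)CCC1 | intermediate
14 | (2S,3R)-3-(4-methoxyphenyl)-2-[6-(2-methyl-1,3-dioxolan-2-yl)-3-oxo-2-(trimethylsilyl)hexyl]cyclohexan-1-one (both epimers at the silylated carbon) | O=C1CCC[C@@H](c2ccc(OC)cc2)[C@@H]1CC([Si](C)(C)C)C(=O)CCCC3(C)OCCO3 | intermediate
15 | (2S,3R)-3-(4-methoxyphenyl)-2-[6-(2-methyl-1,3-dioxolan-2-yl)-3-oxohexyl]cyclohexan-1-one | O=C1CCC[C@@H](c2ccc(OC)cc2)[C@@H]1CCC(=O)CCCC3(C)OCCO3 | intermediate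
16 | (1R,2S)-2-[6-(2-methyl-1,3-dioxolan-2-yl)-3-oxohexyl]-3-oxocyclohexane-1-carboxylic acid | O=C1CCC[C@@H](C(=O)O)[C@@H]1CCC(=O)CCCC3(C)OCCO3 | intermediate
17 | methyl (1R,2S)-2-[6-(2-methyl-1,3-dioxolan-2-yl)-3-oxohexyl]-3-oxocyclohexane-1-carboxylate | O=C1CCC[C@@H](C(=O)OC)[C@@H]1CCC(=O)CCCC3(C)OCCO3 | intermediate
18 | methyl (1R,8aS)-5-[2-(2-methyl-1,3-dioxolan-2-yl)ethyl]-6-oxo-1,2,3,4,6,7,8,8a-octahydronaphthalene-1-carboxylate | COC(=O)[C@@H]1CCCC2=C(CCC3(C)OCCO3)C(=O)CC[C@@H]12 | intermediate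
19 | potassium (4aS,5R)-5-(methoxycarbonyl)-1-[2-(2-methyl-1,3-dioxolan-2-yl)ethyl]-3,4,4a,5,6,7-hexahydronaphthalen-2-olate | COC(=O)[C@@H]1CCC=C2C(CCC3(C)OCCO3)=C([O-])CC[C@@H]12.[K+] | intermediate
20 | methyl (1R,5R,8aS)-5-methyl-5-[2-(2-methyl-1,3-dioxolan-2-yl)ethyl]-6-oxo-1,2,3,5,6,7,8,8a-octahydronaphthalene-1-carboxylate | COC(=O)[C@@H]1CCC=C2[C@H]1CCC(=O)[C@]2(C)CCC3(C)OCCO3 | intermediate
21 | methyl (1R,5S,8aS)-5-methyl-6-methylidene-5-[2-(2-methyl-1,3-dioxolan-2-yl)ethyl]-1,2,3,5,6,7,8,8a-octahydronaphthalene-1-carboxylate | COC(=O)[C@@H]1CCC=C2[C@H]1CCC(=C)[C@]2(C)CCC3(C)OCCO3 | intermediate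
22 | methyl (1R,5S,6R,8aS)-5,6-dimethyl-5-[2-(2-methyl-1,3-dioxolan-2-yl)ethyl]-1,2,3,5,6,7,8,8a-octahydronaphthalene-1-carboxylate | COC(=O)[C@@H]1CCC=C2[C@H]1CC[C@@H](C)[C@]2(C)CCC3(C)OCCO3 | intermediate
23 | lithium ester enolate of 22 (C4=C(OMe)OLi, other centres as in 22) | COC(O[Li])=C1CCC=C2[C@H]1CC[C@@H](C)[C@]2(C)CCC3(C)OCCO3 | intermediate
24 | methyl (1S,5S,6R,8aR)-1,5,6-trimethyl-5-[2-(2-methyl-1,3-dioxolan-2-yl)ethyl]-1,2,3,5,6,7,8,8a-octahydronaphthalene-1-carboxylate | COC(=O)[C@@]1(C)CCC=C2[C@H]1CC[C@@H](C)[C@]2(C)CCC3(C)OCCO3 | intermediate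
25 | methyl (1S,5S,6R,8aR)-1,5,6-trimethyl-5-(3-oxobutyl)-1,2,3,5,6,7,8,8a-octahydronaphthalene-1-carboxylate | COC(=O)[C@@]1(C)CCC=C2[C@H]1CC[C@@H](C)[C@]2(C)CCC(C)=O | intermediate
26 | methyl (1S,5S,6R,8aR)-5-[(3E)-5-ethoxy-3-methyl-5-oxopent-3-en-1-yl]-1,5,6-trimethyl-1,2,3,5,6,7,8,8a-octahydronaphthalene-1-carboxylate | COC(=O)[C@@]1(C)CCC=C2[C@H]1CC[C@@H](C)[C@]2(C)CC/C(C)=C/C(=O)OCC | intermediate
27 | methyl (1S,5S,6R,8aR)-5-[(3E)-5-hydroxy-3-methylpent-3-en-1-yl]-1,5,6-trimethyl-1,2,3,5,6,7,8,8a-octahydronaphthalene-1-carboxylate | COC(=O)[C@@]1(C)CCC=C2[C@H]1CC[C@@H](C)[C@]2(C)CC/C(C)=C/CO | intermediate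
28 | methyl (1S,5S,6R,8aR)-5-{2-[(2S,3S)-3-(hydroxymethyl)-2-methyloxiran-2-yl]ethyl}-1,5,6-trimethyl-1,2,3,5,6,7,8,8a-octahydronaphthalene-1-carboxylate | COC(=O)[C@@]1(C)CCC=C2[C@H]1CC[C@@H](C)[C@]2(C)CC[C@]3(C)O[C@H]3CO | intermediate
29 | methyl (1S,5S,6R,8aR)-1,5,6-trimethyl-5-[(3R,4S)-3,4,5-trihydroxy-3-methylpentyl]-1,2,3,5,6,7,8,8a-octahydronaphthalene-1-carboxylate | COC(=O)[C@@]1(C)CCC=C2[C@H]1CC[C@@H](C)[C@]2(C)CC[C@@](C)(O)[C@H](CO)O | intermediate
30 | methyl (1S,5S,6R,8aR)-5-[(3R,4S)-4,5-bis(acetyloxy)-3-hydroxy-3-methylpentyl]-1,5,6-trimethyl-1,2,3,5,6,7,8,8a-octahydronaphthalene-1-carboxylate | COC(=O)[C@@]1(C)CCC=C2[C@H]1CC[C@@H](C)[C@]2(C)CC[C@@](C)(O)[C@H](COC(C)=O)OC(C)=O | target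

**Step count and risks**

Total steps: 19. Longest linear sequence: 17 steps (steps 1–3, then 6–19).

The three steps most likely to fail:

Step 7 (oxidative degradation of the anisyl ring beside a dioxolane and two enolisable ketones). The fallback sets out from 10 and comes back at 16; it carries the carboxyl as an (E)-alkenyl group that ozone cleaves without touching the ketal. Hydrozirconation of hex-1-yne with Cp2Zr(H)Cl and [Rh(cod)(MeCN)2]BF4/(R)-BINAP-catalysed 1,4-addition to 10 give the zirconium enolate chlorobis(cyclopentadienyl){[(3S)-3-[(1E)-hex-1-en-1-yl]cyclohex-1-en-1-yl]oxy}zirconium F1. Me3SiCl converts it into trimethyl{[(3S)-3-[(1E)-hex-1-en-1-yl]cyclohex-1-en-1-yl]oxy}silane F2. MeLi gives lithium (3S)-3-[(1E)-hex-1-en-1-yl]cyclohex-1-en-1-olate F3, which adds to 6 to give (2S,3S)-3-[(1E)-hex-1-en-1-yl]-2-[6-(2-methyl-1,3-dioxolan-2-yl)-3-oxo-2-(trimethylsilyl)hexyl]cyclohexan-1-one F4. KF/MeOH gives (2S,3S)-3-[(1E)-hex-1-en-1-yl]-2-[6-(2-methyl-1,3-dioxolan-2-yl)-3-oxohexyl]cyclohexan-1-one F5. Ozonolysis (O3, CH2Cl2/MeOH, −78 °C; Me2S) gives (1R,2S)-2-[6-(2-methyl-1,3-dioxolan-2-yl)-3-oxohexyl]-3-oxocyclohexane-1-carbaldehyde F6, and NaClO2/NaH2PO4/2-methylbut-2-ene oxidation returns 16.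

Step 10 (deconjugative methylation: C1 versus C5 deprotonation, O-alkylation, over-methylation at C7, facial selectivity at C9). The fallback sets out from 18 and comes back at 20. The thermodynamic silyl dienol ether methyl (1R,8aS)-5-[2-(2-methyl-1,3-dioxolan-2-yl)ethyl]-6-[(trimethylsilyl)oxy]-1,2,3,7,8,8a-hexahydronaphthalene-1-carboxylate F7 is made with Me3SiCl, NaI and Et3N in MeCN, purified, and its alkene positions checked. Fluoride-mediated C-methylation (benzyltrimethylammonium fluoride, MeI, THF, 4 Å MS) of this regiodefined precursor then gives 20 without excess strong base.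

Step 12 (hydrogenation: alkene isomerisation on Pd, facial selectivity at C8, over-reduction of C1=C10). The fallback sets out from 21 and comes back at 22. Hydroboration with 9-BBN from the same open face, then NaBO3, gives methyl (1R,5S,6R,8aS)-6-(hydroxymethyl)-5-methyl-5-[2-(2-methyl-1,3-dioxolan-2-yl)ethyl]-1,2,3,5,6,7,8,8a-octahydronaphthalene-1-carboxylate F8; the syn delivery of H to C8 sets the same configuration and the trisubstituted alkene is left alone. I2/PPh3/imidazole gives methyl (1R,5S,6R,8aS)-6-(iodomethyl)-5-methyl-5-[2-(2-methyl-1,3-dioxolan-2-yl)ethyl]-1,2,3,5,6,7,8,8a-octahydronaphthalene-1-carboxylate F9, and Bu3SnH/AIBN reduction gives 22.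

**Further compounds**
F1 | step 7 | chlorobis(cyclopentadienyl){[(3S)-3-[(1E)-hex-1-en-1-yl]cyclohex-1-en-1-yl]oxy}zirconium | Cl[Zr](C1C=CC=C1)(C1C=CC=C1)OC1=C[C@H](/C=C/CCCC)CCC1
F2 | step 7 | trimethyl{[(3S)-3-[(1E)-hex-1-en-1-yl]cyclohex-1-en-1-yl]oxy}silane | C[Si](C)(C)OC1=C[C@H](/C=C/CCCC)CCC1
F3 | step 7 | lithium (3S)-3-[(1E)-hex-1-en-1-yl]cyclohex-1-en-1-olate | [Li]OC1=C[C@H](/C=C/CCCC)CCC1
F4 | step 7 | (2S,3S)-3-[(1E)-hex-1-en-1-yl]-2-[6-(2-methyl-1,3-dioxolan-2-yl)-3-oxo-2-(trimethylsilyl)hexyl]cyclohexan-1-one (both epimers at the silylated carbon) | O=C1CCC[C@@H](/C=C/CCCC)[C@@H]1CC([Si](C)(C)C)C(=O)CCCC2(C)OCCO2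
F5 | step 7 | (2S,3S)-3-[(1E)-hex-1-en-1-yl]-2-[6-(2-methyl-1,3-dioxolan-2-yl)-3-oxohexyl]cyclohexan-1-one | O=C1CCC[C@@H](/C=C/CCCC)[C@@H]1CCC(=O)CCCC2(C)OCCO2
F6 | step 7 | (1R,2S)-2-[6-(2-methyl-1,3-dioxolan-2-yl)-3-oxohexyl]-3-oxocyclohexane-1-carbaldehyde | O=C1CCC[C@@H](C=O)[C@@H]1CCC(=O)CCCC2(C)OCCO2
F7 | step 10 | methyl (1R,8aS)-5-[2-(2-methyl-1,3-dioxolan-2-yl)ethyl]-6-[(trimethylsilyl)oxy]-1,2,3,7,8,8a-hexahydronaphthalene-1-carboxylate | COC(=O)[C@@H]1CCC=C2C(CCC3(C)OCCO3)=C(O[Si](C)(C)C)CC[C@@H]12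
F8 | step 12 | methyl (1R,5S,6R,8aS)-6-(hydroxymethyl)-5-methyl-5-[2-(2-methyl-1,3-dioxolan-2-yl)ethyl]-1,2,3,5,6,7,8,8a-octahydronaphthalene-1-carboxylate | COC(=O)[C@@H]1CCC=C2[C@H]1CC[C@@H](CO)[C@]2(C)CCC3(C)OCCO3
F9 | step 12 | methyl (1R,5S,6R,8aS)-6-(iodomethyl)-5-methyl-5-[2-(2-methyl-1,3-dioxolan-2-yl)ethyl]-1,2,3,5,6,7,8,8a-octahydronaphthalene-1-carboxylate | COC(=O)[C@@H]1CCC=C2[C@H]1CC[C@@H](CI)[C@]2(C)CCC3(C)OCCO3
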